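**Retrosynthetic overview**
1. The target comes from one global i-Bu2AlH reduction of a triester (C3 methyl ester, C5 methyl cinnamate, phenol pivalate). The cinnamate comes from a Heck coupling of a 5-bromide with methyl acrylate.
2. The trans-2-aryl-2,3-dihydrobenzofuran-3-carboxylate comes from oxidative ring contraction of an (S)-flavanone. Ring-A carbon C4a shifts from C4 to C3, C4 leaves the ring as CO2Me, and C2 dictates C3.
3. The (S)-flavanone comes from an enantioselective oxa-Michael closure (new catalyst use) of a 2'-hydroxychalcone. The chalcone comes from a Claisen–Schmidt union of an acetophenone and an aldehyde.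
4. The aldehyde comes from p-cresol (tetrabromination/hydrolysis, double methoxylation, pivalate). The acetophenone comes from 4-bromophenol and acetyl chloride (Fries, iodination, selective methoxylation).
5. Ring order: both benzene rings are bought. The six-membered pyranone ring is closed first and is then contracted to the five-membered dihydrofuran ring.

Assumption: the sense of induction of the step 8 catalyst cannot be predicted. The route is written for whichever antipode of this tert-leucine-derived catalyst gives the (S)-flavanone.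

**Step 1**
Reactants: 1 p-cresol (4-methylphenol)
Product: 4 3,5-dibromo-4-hydroxybenzaldehyde, via 2,6-dibromo-4-methylphenol 2 (not isolated), via 2,6-dibromo-4-(dibromomethyl)phenol 3 (not isolated)
Conditions: Br2 (4.1 equiv), o-dichlorobenzene, 35 °C then 155 °C; then H2O/aq HBr, 100 °C
Reagents that add atoms: bromine BrBr; water O
Why: Electrophilic aromatic bromination fills both positions ortho to OH, hot benzylic radical bromination takes the methyl group to CHBr2, and hydrolysis of the gem-dibromide gives the aldehyde, with no stereocentre involved.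

**Step 2**
Reactants: 4 3,5-dibromo-4-hydroxybenzaldehyde
Product: 5 syringaldehyde (4-hydroxy-3,5-dimethoxybenzaldehyde)
Conditions: NaOMe (4.5 equiv), CuCl (0.15 equiv), DMF/MeOH, 115 °C; then aq HCl
Reagents that add atoms: sodium methoxide C[O-].[Na+]
Why: Copper-catalysed Ullmann-type methoxylation replaces both aryl bromides, and the phenoxide form keeps the aldehyde inert to methoxide.

**Step 3**
Reactants: 5 syringaldehyde
Product: 6 4-formyl-2,6-dimethoxyphenyl pivalate
Conditions: t-BuCOCl (1.2 equiv), Et3N, DMAP (cat.), CH2Cl2, 0 °C to rt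
Reagents that add atoms: pivaloyl chloride CC(C)(C)C(=O)Cl
Why: This simple O-acylation gives a pivalate that shields the phenol from the later trivalent-iodine oxidant, lowers the migratory aptitude of ring B, survives Lewis and Brønsted acid, and falls off in the final hydride step.

**Step 4**
Reactants: 7 4-bromophenol; 8 acetyl chloride
Product: 10 1-(5-bromo-2-hydroxyphenyl)ethanone, via 4-bromophenyl acetate 9 (not isolated)
Conditions: neat, 60 °C, 1 h; then AlCl3 (1.6 equiv), 135 °C, 3 h; ice/aq HCl
Reagents that add atoms: none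
Why: O-acetylation is followed by a Fries rearrangement in which the blocked para position and the stable aluminium chelate send the acyl group ortho to the oxygen.

**Step 5**
Reactants: 10 1-(5-bromo-2-hydroxyphenyl)ethanone
Product: 11 1-(5-bromo-2-hydroxy-3-iodophenyl)ethanone
Conditions: NIS (1.1 equiv), p-TsOH·H2O (cat.), MeCN, reflux
Reagents that add atoms: N-iodosuccinimide O=C1CCC(=O)N1I
Why: Electrophilic aromatic iodination goes to C3, the only free position activated by the OH group.

**Step 6**
Reactants: 11 1-(5-bromo-2-hydroxy-3-iodophenyl)ethanone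
Product: 12 1-(5-bromo-2-hydroxy-3-methoxyphenyl)ethanone
Conditions: NaOMe (4 equiv, in MeOH), CuI (0.15 equiv), DMF, 90 °C; then aq HCl
Reagents that add atoms: sodium methoxide C[O-].[Na+]
Why: In this Ullmann-type methoxylation the C–I bond next to the phenoxide reacts much faster than the electron-rich C–Br bond para to it, so the bromide is kept for the Heck step.

**Step 7**
Reactants: 12 1-(5-bromo-2-hydroxy-3-methoxyphenyl)ethanone; 6 4-formyl-2,6-dimethoxyphenyl pivalate
Product: 13 4-[(E)-3-(5-bromo-2-hydroxy-3-methoxyphenyl)-3-oxoprop-1-enyl]-2,6-dimethoxyphenyl pivalate (2'-hydroxychalcone)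
Conditions: BF3·OEt2 (0.5 equiv), 1,4-dioxane, rt, 3 h
Reagents that add atoms: none
Why: The Lewis-acid Claisen–Schmidt condensation enolises the chelated ketone and dehydrates the aldol to the thermodynamic E enone without the hydroxide that would cleave the aryl pivalate.

**Step 8**
Reactants: 13 2'-hydroxychalcone
Product: 14 4-[(2S)-6-bromo-8-methoxy-4-oxochroman-2-yl]-2,6-dimethoxyphenyl pivalate ((S)-flavanone)
Conditions: N-[3,5-bis(trifluoromethyl)phenyl]-N'-[3,3-dimethyl-1-{[tris(4-methoxyphenyl)-λ5-phosphanylidene]amino}butan-2-yl]thiourea (10 mol%, enantiomer as required for 14), toluene, −30 °C, stopped near 90% conversion; AcOH quench at −30 °C; one recrystallisation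
Reagents that add atoms: none
Why: Proposed new method: this is an enantioselective 6-endo-trig intramolecular oxa-Michael addition of an unactivated 2'-hydroxychalcone under a superbasic bifunctional iminophosphorane–thiourea, a catalyst class not yet applied to phenol-to-chalcone closure, in which the iminophosphorane deprotonates the bromine-acidified 2'-OH to a tight chiral ion pair, the thiourea holds the s-cis enone carbonyl, the phenoxide attacks one face of the β-carbon to set C2 as S, the iminophosphonium N–H protonates the enolate, and at −30 °C the far less acidic C3–H of the product is removed too slowly for retro-addition to erode the kinetic ee; the closest known reaction types are the cinchona–thiourea oxa-Michael closure of α-carboxylate-activated 2'-hydroxychalcones and the iminophosphorane-catalysed oxa-Michael addition of alcohols to unactivated enoates.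

**Step 9**
Reactants: 14 (S)-flavanone
Product: 17 methyl (2S,3S)-5-bromo-2-[3,5-dimethoxy-4-(pivaloyloxy)phenyl]-7-methoxy-2,3-dihydrobenzofuran-3-carboxylate (2,3-trans), via methyl enol ether 15 (not isolated), via 3-iodanyl dimethyl ketal 16 (not isolated)
Conditions: PhI(OAc)2 (1.2 equiv), HC(OMe)3 (solvent), conc. H2SO4 (0.5 equiv), rt, 2 h
Reagents that add atoms: trimethyl orthoformate COC(OC)OC
Why: In this hypervalent-iodine oxidative ring contraction of a flavanone (cationic 1,2-aryl shift), the iodane adds to C3 of enol ether 15 anti to the C2 aryl group, ring-A carbon C4a then migrates from C4 to C3 with inversion as PhI leaves, and the ketal carbon becomes the exocyclic ester, so the untouched C2 centre fixes C3 trans to it.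

**Step 10**
Reactants: 17 bromo ester; 18 methyl acrylate
Product: 19 methyl (2S,3S)-2-[3,5-dimethoxy-4-(pivaloyloxy)phenyl]-7-methoxy-5-[(E)-3-methoxy-3-oxoprop-1-enyl]-2,3-dihydrobenzofuran-3-carboxylate
Conditions: Pd2(dba)3 (1.5 mol%), [HP(t-Bu)3]BF4 (6 mol%), Cy2NMe (1.2 equiv), 1,4-dioxane, 70 °C
Reagents that add atoms: none
Why: The Mizoroki–Heck reaction with an electron-rich bulky phosphine couples the deactivated aryl bromide at mild temperature, gives the E alkene by syn insertion and syn β-hydride elimination, and uses a hindered amine too weak to deprotonate C3.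

**Step 11**
Reactants: 19 triester
Product: 20 4-[(2S,3R)-3-(hydroxymethyl)-5-[(E)-3-hydroxyprop-1-enyl]-7-methoxy-2,3-dihydrobenzofuran-2-yl]-2,6-dimethoxyphenol (target)
Conditions: i-Bu2AlH (8 equiv), CH2Cl2, −78 °C to 0 °C; aq KNaC4H4O6
Reagents that add atoms: none
Why: This hydride reduction of esters takes the C3 ester to CH2OH, the enoate to the allylic alcohol by pure 1,2-reduction, and the pivalate to the free phenol in one operation, and it touches no stereocentre (the C3 descriptor changes from S to R only through the priority change).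

**Compound list**
1 | p-cresol | Cc1ccc(O)cc1 | starting material
2 | 2,6-dibromo-4-methylphenol | Cc1cc(Br)c(O)c(Br)c1 | intermediate
3 | 2,6-dibromo-4-(dibromomethyl)phenol | BrC(Br)c1cc(Br)c(O)c(Br)c1 | intermediate
4 | 3,5-dibromo-4-hydroxybenzaldehyde | O=Cc1cc(Br)c(O)c(Br)c1 | intermediate
5 | syringaldehyde | COc1cc(C=O)cc(OC)c1O | intermediate
6 | 4-formyl-2,6-dimethoxyphenyl pivalate | COc1cc(C=O)cc(OC)c1OC(=O)C(C)(C)C | intermediate
7 | 4-bromophenol | Oc1ccc(Br)cc1 | starting material
8 | acetyl chloride | CC(=O)Cl | starting material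
9 | 4-bromophenyl acetate | CC(=O)Oc1ccc(Br)cc1 | intermediate
10 | 1-(5-bromo-2-hydroxyphenyl)ethanone | CC(=O)c1cc(Br)ccc1O | intermediate
11 | 1-(5-bromo-2-hydroxy-3-iodophenyl)ethanone | CC(=O)c1cc(Br)cc(I)c1O | intermediate
12 | 1-(5-bromo-2-hydroxy-3-methoxyphenyl)ethanone | CC(=O)c1cc(Br)cc(OC)c1O | intermediate
13 | (E)-2'-hydroxychalcone pivalate | COc1cc(/C=C/C(=O)c2cc(Br)cc(OC)c2O)cc(OC)c1OC(=O)C(C)(C)C | intermediate
14 | (2S)-flavanone pivalate | COc1cc([C@H]2Oc3c(OC)cc(Br)cc3C(=O)C2)cc(OC)c1OC(=O)C(C)(C)C | intermediate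
15 | 4-[(2S)-6-bromo-4,8-dimethoxy-2H-chromen-2-yl]-2,6-dimethoxyphenyl pivalate (methyl enol ether) | COc1cc([C@H]2Oc3c(OC)cc(Br)cc3C(OC)=C2)cc(OC)c1OC(=O)C(C)(C)C | intermediate
16 | 4-{(2R,3R)-3-[acetoxy(phenyl)-λ3-iodanyl]-6-bromo-4,4,8-trimethoxychroman-2-yl}-2,6-dimethoxyphenyl pivalate (iodine trans to the aryl group) | COc1cc([C@H]2Oc3c(OC)cc(Br)cc3C(OC)(OC)[C@@H]2I(OC(C)=O)c2ccccc2)cc(OC)c1OC(=O)C(C)(C)C | intermediate
17 | methyl (2S,3S)-5-bromo-2-[3,5-dimethoxy-4-(pivaloyloxy)phenyl]-7-methoxy-2,3-dihydrobenzofuran-3-carboxylate | COc1cc([C@H]2Oc3c(OC)cc(Br)cc3[C@@H]2C(=O)OC)cc(OC)c1OC(=O)C(C)(C)C | intermediate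
18 | methyl acrylate | C=CC(=O)OC | starting material
19 | methyl (2S,3S)-2-[3,5-dimethoxy-4-(pivaloyloxy)phenyl]-7-methoxy-5-[(E)-3-methoxy-3-oxoprop-1-enyl]-2,3-dihydrobenzofuran-3-carboxylate | COc1cc([C@H]2Oc3c(OC)cc(/C=C/C(=O)OC)cc3[C@@H]2C(=O)OC)cc(OC)c1OC(=O)C(C)(C)C | intermediate
20 | 4-[(2S,3R)-3-(hydroxymethyl)-5-[(E)-3-hydroxyprop-1-enyl]-7-methoxy-2,3-dihydrobenzofuran-2-yl]-2,6-dimethoxyphenol | COc1cc([C@H]2Oc3c(OC)cc(/C=C/CO)cc3[C@@H]2CO)cc(OC)c1O | target

**Step count**
- Total steps: 11.
- Longest linear sequence: 8 steps (4, 5, 6, 7, 8, 9, 10, 11). The branch 1, 2, 3 followed by 7 to 11 is equally long.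

**The three steps most likely to fail**

Step 8 (the new step). The addition is reversible, so the ee can erode, conversion may stall at the chalcone/flavanone equilibrium, and the facial selectivity is untested. The fallback uses known chemistry and sets out from 13. NaOAc in refluxing EtOH closes the ring without control to the racemic flavanone F1. Asymmetric transfer hydrogenation run as a kinetic resolution (Cp*RhCl[(R,R)-TsDPEN] 1 mol%, HCO2H/Et3N, EtOAc, rt, stopped near 52% conversion) reduces only the (R)-ketone to the (2R,4R)-cis-flavan-4-ol F2. This alcohol is removed by chromatography. The unreacted ketone is 14 in high ee, where the route is rejoined, with a maximum yield of 50%.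

Step 9. Dehydrogenation to the flavone, migration of ring B to an isoflavone, and oxidation of the methoxyarenes all compete with the contraction. Ring A also carries a deactivating bromine. The fallback sets out from 14. CuBr2 in refluxing EtOAc/CHCl3 gives the 2,3-trans 3-bromoflavanone F3. HC(OMe)3 with p-TsOH in MeOH turns it into the bromo dimethyl ketal F4. ZnBr2 (0.2 equiv) in toluene at 100 °C then triggers the non-oxidative 1,2-aryl shift of the α-halo ketal, in which C4a displaces bromide at C3 with inversion. This comes back to the route at 17.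

Step 6. Partial exchange of the C–Br bond, hydrodeiodination, and self-condensation of the methyl ketone are possible. The fallback sets out from 10 and skips step 5. Duff formylation (hexamethylenetetramine, CF3CO2H, reflux, then aq HCl) gives 3-acetyl-5-bromo-2-hydroxybenzaldehyde F5. Dakin oxidation (H2O2, aq NaOH, rt) gives 1-(5-bromo-2,3-dihydroxyphenyl)ethanone F6. Methylation of its dianion (NaH 2.0 equiv, DMSO, then MeI 1.0 equiv) takes place at the more nucleophilic, non-chelated 3-oxide. This comes back to the route at 12.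

**Further compounds**
F1 | step 8 | racemic 4-(6-bromo-8-methoxy-4-oxochroman-2-yl)-2,6-dimethoxyphenyl pivalate | COc1cc(C2Oc3c(OC)cc(Br)cc3C(=O)C2)cc(OC)c1OC(=O)C(C)(C)C
F2 | step 8 | 4-[(2R,4R)-6-bromo-4-hydroxy-8-methoxychroman-2-yl]-2,6-dimethoxyphenyl pivalate | COc1cc([C@@H]2Oc3c(OC)cc(Br)cc3[C@H](O)C2)cc(OC)c1OC(=O)C(C)(C)C
F3 | step 9 | 4-[(2R,3R)-3,6-dibromo-8-methoxy-4-oxochroman-2-yl]-2,6-dimethoxyphenyl pivalate | COc1cc([C@H]2Oc3c(OC)cc(Br)cc3C(=O)[C@@H]2Br)cc(OC)c1OC(=O)C(C)(C)C
F4 | step 9 | 4-[(2R,3R)-3,6-dibromo-4,4,8-trimethoxychroman-2-yl]-2,6-dimethoxyphenyl pivalate | COc1cc([C@H]2Oc3c(OC)cc(Br)cc3C(OC)(OC)[C@@H]2Br)cc(OC)c1OC(=O)C(C)(C)C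
F5 | step 6 | 3-acetyl-5-bromo-2-hydroxybenzaldehyde | CC(=O)c1cc(Br)cc(C=O)c1O
F6 | step 6 | 1-(5-bromo-2,3-dihydroxyphenyl)ethanone | CC(=O)c1cc(Br)cc(O)c1O
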